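**Assumption:** the target has no stereocentre. The three carbinol carbons of 11 and 12 form without control (mixtures of diastereomers) and become CH2 in step 7. Both starting aldehydes are taken as commercial.

## Retrosynthetic overview

- Feature: each ether oxygen sits on a ring carbon para to an allyl-bearing carbon, the A–B oxygen on C-4 of end ring A and the B–C oxygen on C-4 of central ring B. With CHO written for each allyl, these two carbons become the C–F carbons of para-fluorobenzaldehydes.
- Late disconnections: MOM cleavage, then three allyl groups back to three formyl groups (vinyl addition, carbonate, Pd/formate hydrogenolysis).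
- Key disconnection: both diaryl ether C–O bonds of the MOM-protected trialdehyde, made by two successive fluoride displacements in one flask. The components are 4-fluoro-3-methoxybenzaldehyde (ring A), 4-fluoro-3-hydroxy-5-methoxybenzaldehyde (ring B, nucleophile first, electrophile second) and 4-O-MOM-5-hydroxyvanillin (ring C).
- Ring B piece: lithiation next to fluorine, borylation and oxidation of the dioxolane of the ring A aldehyde. Ring C piece: selective 4-O-MOM protection of 3,4-dihydroxy-5-methoxybenzaldehyde.
- No ring is formed in the route; all three benzene rings are bought.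

Key step: step 4

## Route

Step 1
Reactants: 1 4-fluoro-3-methoxybenzaldehyde
Product: 2 2-(4-fluoro-3-methoxyphenyl)-1,3-dioxolane
Conditions: HOCH2CH2OH, p-TsOH·H2O (cat.), toluene, reflux, Dean–Stark
Reagents that add atoms: ethylene glycol, OCCO
Why: Acid-catalysed acetalisation with azeotropic removal of water masks the aldehyde against the lithium amide of step 2.

Step 2
Reactants: 2 2-(4-fluoro-3-methoxyphenyl)-1,3-dioxolane
Product: 6 4-fluoro-3-hydroxy-5-methoxybenzaldehyde, via aryllithium 3 (not isolated), via lithium arylborate 4 (not isolated), via phenol acetal 5 (not isolated)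
Conditions: LiTMP (from TMPH, n-BuLi) added to 2 and B(OiPr)3, THF, −78 °C; AcOH, 30% H2O2, 0 °C → rt; Na2SO3; 2 M HCl, THF, rt
Reagents that add atoms: hydrogen peroxide, OO (phenol oxygen); water, O (carbonyl oxygen after acetal hydrolysis); triisopropyl borate, CC(C)OB(OC(C)C)OC(C)C (atoms only in intermediate 4)
Why: Directed ortho-metalation by the bulky amide removes the most acidic ring proton, H-5 next to fluorine (H-2 between OMe and the acetal is less acidic and shielded); the aryllithium is trapped at once by the borate in the flask before LiF can be lost to an aryne, oxidative aryl migration from boron to oxygen gives the phenol, and acid hydrolysis of the dioxolane frees the aldehyde.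

Step 3
Reactants: 7 3,4-dihydroxy-5-methoxybenzaldehyde (5-hydroxyvanillin)
Product: 8 3-hydroxy-5-methoxy-4-(methoxymethoxy)benzaldehyde
Conditions: MOMCl (1.05 equiv), K2CO3 (1.05 equiv), acetone, 0 °C → rt
Reagents that add atoms: chloromethyl methyl ether, COCCl
Why: Williamson-type O-alkylation; the 4-OH para to the formyl group is the more acidic phenol, so one equivalent of K2CO3 should form only that phenoxide, which MOMCl caps while the 3-OH stays free.

Step 4
Reactants: 6 4-fluoro-3-hydroxy-5-methoxybenzaldehyde; 1 4-fluoro-3-methoxybenzaldehyde; 8 3-hydroxy-5-methoxy-4-(methoxymethoxy)benzaldehyde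
Product: 10 3-(4-formyl-2-methoxyphenoxy)-4-[5-formyl-3-methoxy-2-(methoxymethoxy)phenoxy]-5-methoxybenzaldehyde, via fluoro diaryl ether 9 (not isolated)
Conditions: 6 added slowly to 1 (1.05 equiv), K2CO3, 4 Å MS, DMSO, 90 °C, Ar; then 8 (1.2 equiv), Cs2CO3, 120–130 °C
Reagents that add atoms: none
Why: Each C–O bond forms by addition–elimination: a phenoxide adds to the C–F carbon, the Meisenheimer adduct is stabilised by the para formyl group, and fluoride leaves; the closest known reaction type is the diaryl ether synthesis from phenoxides and 4-fluorobenzaldehydes, run here twice in one flask. No ring closes and no stereocentre is formed. The step needs chemoselectivity between the two fluorides: as its potassium phenoxide, 6 carries O− next to its own C–F carbon and cannot stabilise a Meisenheimer adduct, so it acts only as the nucleophile towards 1; once O-arylated (9), that fluoride is para to CHO on a neutral ring and becomes the electrophile for the phenoxide of 8. Slow addition of 6 to a slight excess of 1 keeps free phenoxide of 6 low while 9 is present, and the fluoride of 9, flanked by two ortho oxygens, is slower than that of 1, so chain growth between central units should stay minor. Compound 8 can react only through O-3 because O-4 carries the MOM group, and Cs2CO3 at the higher temperature supplies the more reactive phenoxide needed for the hindered second displacement.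

Step 5
Reactants: 10 MOM-protected trialdehyde
Product: 11 1-{3-[4-(1-hydroxyprop-2-enyl)-2-methoxyphenoxy]-4-[5-(1-hydroxyprop-2-enyl)-3-methoxy-2-(methoxymethoxy)phenoxy]-5-methoxyphenyl}prop-2-en-1-ol (mixture of diastereomers)
Conditions: CH2=CHMgBr (4.5 equiv), THF, −78 → 0 °C; aq NH4Cl
Reagents that add atoms: vinylmagnesium bromide, C=C[Mg]Br
Why: Grignard 1,2-addition to three non-enolisable aryl aldehydes; the three carbinol centres form without control, which does not matter because all three become CH2 in step 7.

Step 6
Reactants: 11 tris(allylic alcohol)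
Product: 12 tris(methyl carbonate) of 11 (mixture of diastereomers, used crude)
Conditions: ClCO2Me, pyridine, DMAP (cat.), CH2Cl2, 0 °C
Reagents that add atoms: methyl chloroformate, COC(=O)Cl
Why: DMAP-catalysed acylation of the secondary alcohols by the chloroformate gives allylic carbonates, which zerovalent palladium ionises readily.

Step 7
Reactants: 12 tris(methyl carbonate)
Product: 13 1-(methoxymethoxy)-2-methoxy-4-(prop-2-enyl)-6-[2-methoxy-6-(2-methoxy-4-(prop-2-enyl)phenoxy)-4-(prop-2-enyl)phenoxy]benzene (MOM ether of the target)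
Conditions: Pd(OAc)2 (cat.), PBu3, HCO2H, Et3N, THF, 50 °C
Reagents that add atoms: none
Why: Tsuji formate hydrogenolysis: zerovalent palladium (from Pd(OAc)2 and PBu3) ionises each carbonate to a 1-aryl π-allyl complex, and the palladium formate derived from it loses CO2 with hydride transfer through a six-membered SNi′-type transition state to the aryl-bearing terminus, so each unit should emerge as ArCH2CH=CH2.

Step 8
Reactants: 13 MOM ether of the target
Product: 14 4-allyl-2-[4-allyl-2-(4-allyl-2-methoxyphenoxy)-6-methoxyphenoxy]-6-methoxyphenol (target)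
Conditions: 2 M HCl, MeOH, 50 °C
Reagents that add atoms: none
Why: Acid-catalysed cleavage of the MOM acetal by trans-acetalisation to methanol; the allyl groups, methyl ethers and diaryl ethers are inert to dilute HCl at this temperature.

## Compound list

1 | 4-fluoro-3-methoxybenzaldehyde | COc1cc(C=O)ccc1F | starting material
2 | 2-(4-fluoro-3-methoxyphenyl)-1,3-dioxolane | COc1cc(C2OCCO2)ccc1F | intermediate
3 | 2-(4-fluoro-3-lithio-5-methoxyphenyl)-1,3-dioxolane (formed in the flask) | COc1cc(C2OCCO2)cc([Li])c1F | intermediate
4 | lithium [5-(1,3-dioxolan-2-yl)-2-fluoro-3-methoxyphenyl]tri(propan-2-yloxy)borate (formed in the flask) | [Li+].COc1cc(C2OCCO2)cc([B-](OC(C)C)(OC(C)C)OC(C)C)c1F | intermediate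
5 | 5-(1,3-dioxolan-2-yl)-2-fluoro-3-methoxyphenol (formed in the flask) | COc1cc(C2OCCO2)cc(O)c1F | intermediate
6 | 4-fluoro-3-hydroxy-5-methoxybenzaldehyde | COc1cc(C=O)cc(O)c1F | intermediate
7 | 3,4-dihydroxy-5-methoxybenzaldehyde | COc1cc(C=O)cc(O)c1O | starting material
8 | 3-hydroxy-5-methoxy-4-(methoxymethoxy)benzaldehyde | COCOc1c(O)cc(C=O)cc1OC | intermediate
9 | 4-fluoro-3-(4-formyl-2-methoxyphenoxy)-5-methoxybenzaldehyde (formed in the flask) | O=Cc1ccc(Oc2cc(C=O)cc(OC)c2F)c(OC)c1 | intermediate
10 | 3-(4-formyl-2-methoxyphenoxy)-4-[5-formyl-3-methoxy-2-(methoxymethoxy)phenoxy]-5-methoxybenzaldehyde | O=Cc1ccc(Oc2cc(C=O)cc(OC)c2Oc2cc(C=O)cc(OC)c2OCOC)c(OC)c1 | intermediate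
11 | tris(1-hydroxyprop-2-enyl) compound, mixture of diastereomers | C=CC(O)c1ccc(Oc2cc(C(O)C=C)cc(OC)c2Oc2cc(C(O)C=C)cc(OC)c2OCOC)c(OC)c1 | intermediate
12 | tris(methyl carbonate) of 11, mixture of diastereomers | C=CC(OC(=O)OC)c1ccc(Oc2cc(C(OC(=O)OC)C=C)cc(OC)c2Oc2cc(C(OC(=O)OC)C=C)cc(OC)c2OCOC)c(OC)c1 | intermediate
13 | MOM ether of the target (three allyl groups) | C=CCc1ccc(Oc2cc(CC=C)cc(OC)c2Oc2cc(CC=C)cc(OC)c2OCOC)c(OC)c1 | intermediate
14 | 4-allyl-2-[4-allyl-2-(4-allyl-2-methoxyphenoxy)-6-methoxyphenoxy]-6-methoxyphenol | C=CCc1ccc(Oc2cc(CC=C)cc(OC)c2Oc2cc(CC=C)cc(OC)c2O)c(OC)c1 | target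

## Step count

Total: 8 steps. Longest linear sequence: 7 steps (steps 1, 2, 4, 5, 6, 7, 8); step 3 is the convergent branch.

## Steps most likely to fail

**Step 4 (key step).** The second displacement may stall at the fluoride flanked by two ortho oxygens. Central units may also link to each other when free phenoxide of 6 meets 9, and the aryloxy group on the activated ring A carbon may be exchanged by the incoming phenoxide at the high temperature.

Fallback: this sets out from 8 and 1 and comes back at 10, forming the hindered ether with the opposite polarity by copper catalysis. The phenoxide of 8 (K2CO3, DMSO, 90 °C) is arylated by 1 in an unhindered SNAr to give 3-(4-formyl-2-methoxyphenoxy)-5-methoxy-4-(methoxymethoxy)benzaldehyde F1. HCl in MeOH removes the MOM group to give 3-(4-formyl-2-methoxyphenoxy)-4-hydroxy-5-methoxybenzaldehyde F2. Commercial 5-bromovanillin (COc1cc(C=O)cc(Br)c1O) is capped with MOMCl and K2CO3 to give 3-bromo-5-methoxy-4-(methoxymethoxy)benzaldehyde F3. An Ullmann ether coupling of F2 with F3 (CuI, N,N-dimethylglycine, Cs2CO3, dioxane, 100 °C) should then give 10.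

**Step 2.** Deprotonation may occur at the wrong ring position (H-2 between OMe and the acetal), or the ortho-fluoro aryllithium may lose LiF to an aryne before it is trapped.

Fallback: this sets out from 2 and comes back at 6, replacing deprotonation with sterically controlled C–H borylation. [Ir(OMe)(cod)]2 with 4,4′-di-tert-butyl-2,2′-bipyridine and B2pin2 in THF at 80 °C should borylate the only C–H without a large ortho neighbour (C-5, next to fluorine). This gives 2-[4-fluoro-3-methoxy-5-(4,4,5,5-tetramethyl-1,3,2-dioxaborolan-2-yl)phenyl]-1,3-dioxolane F4. Oxidation with H2O2/NaOH and then 2 M HCl in THF leads through 5 to 6.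

**Step 7.** Hydride delivery may lose regiocontrol at one or more of the three π-allyl units, giving internal propenyl isomers, or a palladium hydride may move the terminal double bonds into conjugation.

Fallback: this sets out from 10 and comes back at 13, building each allyl group by sp3–sp2 cross-coupling. NaBH4 in MeOH/THF at 0 °C reduces the three aldehydes to {3-[4-(hydroxymethyl)-2-methoxyphenoxy]-4-[5-(hydroxymethyl)-3-methoxy-2-(methoxymethoxy)phenoxy]-5-methoxyphenyl}methanol F5. MsCl, Et3N and LiCl in DMF convert it under non-acidic conditions into 5-(chloromethyl)-1-[4-(chloromethyl)-2-methoxyphenoxy]-2-[5-(chloromethyl)-3-methoxy-2-(methoxymethoxy)phenoxy]-3-methoxybenzene F6. A threefold Stille coupling with Bu3SnCH=CH2 and Pd(PPh3)4 in toluene at 90 °C should then give 13.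

## Further compounds

F1 | step 4 | 3-(4-formyl-2-methoxyphenoxy)-5-methoxy-4-(methoxymethoxy)benzaldehyde | O=Cc1ccc(Oc2cc(C=O)cc(OC)c2OCOC)c(OC)c1
F2 | step 4 | 3-(4-formyl-2-methoxyphenoxy)-4-hydroxy-5-methoxybenzaldehyde | O=Cc1ccc(Oc2cc(C=O)cc(OC)c2O)c(OC)c1
F3 | step 4 | 3-bromo-5-methoxy-4-(methoxymethoxy)benzaldehyde | COCOc1c(Br)cc(C=O)cc1OC
F4 | step 2 | 2-[4-fluoro-3-methoxy-5-(4,4,5,5-tetramethyl-1,3,2-dioxaborolan-2-yl)phenyl]-1,3-dioxolane | COc1cc(C2OCCO2)cc(B3OC(C)(C)C(C)(C)O3)c1F
F5 | step 7 | {3-[4-(hydroxymethyl)-2-methoxyphenoxy]-4-[5-(hydroxymethyl)-3-methoxy-2-(methoxymethoxy)phenoxy]-5-methoxyphenyl}methanol | OCc1ccc(Oc2cc(CO)cc(OC)c2Oc2cc(CO)cc(OC)c2OCOC)c(OC)c1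
F6 | step 7 | 5-(chloromethyl)-1-[4-(chloromethyl)-2-methoxyphenoxy]-2-[5-(chloromethyl)-3-methoxy-2-(methoxymethoxy)phenoxy]-3-methoxybenzene | ClCc1ccc(Oc2cc(CCl)cc(OC)c2Oc2cc(CCl)cc(OC)c2OCOC)c(OC)c1
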